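**Plan**

Locants follow cembrane numbering: C1 = ring CH carrying the three-carbon unit C15–C17, C3 = CHOAc, C4 and C7 = oxolane carbons, C8 = carbinol, C11 = ketone, C12 = quaternary carbon bearing the lactone oxygen, C16 = lactone carbonyl.
Retrosynthesis cuts, in order: the C8 silyl ether; the C12–O bond of the seven-membered lactone, with C16 taken back to the methyl of an isopropenyl group; the C11–C12 bond of the 14-membered carbocycle; the O–C7 bond of the oxolane together with C8–OH; C9–C10 and C5–C6 (Claisen rearrangements) and C7–C8 and C3–C4 (isopropenyl additions), back to (R)-limonene oxide.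
Enabling feature: the C11 ketone is bonded to C12, a quaternary carbon with a methyl and the lactone oxygen. This is an O-acylated tertiary acyloin, the adduct of a C11 aldehyde acyl-anion equivalent with a C12 methyl ketone, and that methyl ketone is the one set free by cleaving the ring alkene of limonene.
Forward: the limonene keto aldehyde is extended by two isopropenyl-addition/Claisen iterations; rings arise in the order temporary γ-lactone at C4, oxolane (C4–O–C7), 14-membered carbocycle, seven-membered lactone.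
Stereochemistry: C1 from (R)-limonene; C3 and C4 from Shi epoxidation of the E-C3=C4 alkene and invertive lactonisation at C4; C7 and C8 from a trans-selective syn-oxidative cyclisation onto the E-C7=C8 alkene, relayed from C4; C12 in the ring closure under a chiral triazolylidene.

Key step: step 14

Assumption: (+)-limonene 1,2-oxide (cis/trans mixture), the L-fructose-derived Shi ketone and both antipodes of the aminoindanol triazolium salt are taken as purchasable; carbinol centres that are erased later (in 4, 12 and 13) are carried as mixtures.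

**Route**

Step 1
Reactants: 1 (+)-limonene 1,2-oxide (4R; cis/trans mixture at the epoxide)
Product: 2 (3R)-6-oxo-3-(prop-1-en-2-yl)heptanal
Conditions: H5IO6, THF–H2O, 0 °C to rt
Reagents that add atoms: water, O
Why: Periodic acid hydrolyses the trisubstituted epoxide and cleaves the resulting glycol (Malaprade-type cleavage), so both epoxide diastereomers converge on the keto aldehyde while the isopropenyl group and the stereocentre that becomes C1 are untouched.

Step 2
Reactants: 2 keto aldehyde; 3 2-bromopropene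
Product: 4 (5R,7RS)-7-hydroxy-8-methyl-5-(prop-1-en-2-yl)non-8-en-2-one
Conditions: CrCl2 (4 equiv), NiCl2 (2 mol%), DMF, rt
Reagents that add atoms: 2-bromopropene (3), CC(Br)=C
Why: Nozaki–Hiyama–Kishi coupling: the alkenyl reagent of trivalent chromium formed from 3 adds to aldehydes but not to ketones, so only C3 reacts; the new carbinol centre forms as a mixture that is erased in step 4.

Step 3
Reactants: 4 allylic alcohol
Product: 5 2-methyl-2-[(3R,5RS)-5-hydroxy-6-methyl-3-(prop-1-en-2-yl)hept-6-en-1-yl]-1,3-dioxolane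
Conditions: HOCH2CH2OH, PPTS (cat.), benzene, reflux, Dean–Stark
Reagents that add atoms: ethylene glycol, OCCO
Why: Acid-catalysed ketalisation driven by azeotropic removal of water masks the C12 ketone for the hydride and Grignard steps and keeps it from acting as a dioxirane precursor in step 5; no stereocentre is affected.

Step 4
Reactants: 5 dioxolane alcohol; 6 triethyl orthoacetate
Product: 7 ethyl (4E,7R)-4-methyl-9-(2-methyl-1,3-dioxolan-2-yl)-7-(prop-1-en-2-yl)non-4-enoate
Conditions: MeC(OEt)3, EtCO2H (cat.), 140 °C, EtOH distilled off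
Reagents that add atoms: triethyl orthoacetate (6), CC(OCC)(OCC)OCC
Why: Johnson–Claisen rearrangement of the mixed ketene acetal through a chair transition state with the C2 chain pseudo-equatorial should give the E-C3=C4 trisubstituted alkene and the C5–C6 bond, and it removes the stereocentre made in step 2.

Step 5
Reactants: 7 E ester
Product: 9 (5R)-5-[(1S,3R)-1-hydroxy-5-(2-methyl-1,3-dioxolan-2-yl)-3-(prop-1-en-2-yl)pentyl]-5-methyloxolan-2-one, via epoxy ester 8 (not isolated)
Conditions: L-fructose-derived Shi ketone (30 mol%), KHSO5 (Oxone), K2CO3, Bu4NHSO4, MeCN–CH2(OMe)2–aq. Na2B4O7 buffer, 0 °C; then CSA (10 mol%), wet CH2Cl2, 0 °C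
Reagents that add atoms: potassium peroxymonosulfate, [K+].[O-]S(=O)(=O)OO; water, O
Why: Shi epoxidation: the chiral dioxirane should pick the electron-rich trisubstituted alkene over the 1,1-disubstituted isopropenyl group and, in the enantiomeric catalyst series, give the (3S,4S)-epoxide, which the ester carbonyl then opens 5-exo at the tertiary C4 with inversion to set 3S and 4R.

Step 6
Reactants: 9 hydroxy γ-lactone
Product: 10 (5R)-5-methyl-5-[(1S,3R)-5-(2-methyl-1,3-dioxolan-2-yl)-3-(prop-1-en-2-yl)-1-(triethylsilyloxy)pentyl]oxolan-2-one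
Conditions: Et3SiCl, imidazole, DMAP (cat.), DMF, rt
Reagents that add atoms: chlorotriethylsilane, CC[Si](Cl)(CC)CC
Why: Silylation of the only hydroxyl gives a bulky, non-coordinating ether that survives the hydride and Grignard steps and later steers step 9.

Step 7
Reactants: 10 silylated lactone; 11 isopropenylmagnesium bromide
Product: 13 (3RS,6R,7S,9R)-2,6-dimethyl-11-(2-methyl-1,3-dioxolan-2-yl)-9-(prop-1-en-2-yl)-7-(triethylsilyloxy)undec-1-ene-3,6-diol, via lactol 12 (not isolated)
Conditions: i-Bu2AlH (1.1 equiv), CH2Cl2, −78 °C; then CH2=C(CH3)MgBr (3 equiv), THF, −78 to 0 °C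
Reagents that add atoms: isopropenylmagnesium bromide (11), CC(=C)[Mg]Br
Why: Half-reduction of the lactone to the aluminium lactolate and addition of the alkenyl Grignard reagent to the aldehyde it releases on warming (one-pot reduction–alkylation) should give the diol; the C7 carbinol forms as a mixture that is erased in step 8.

Step 8
Reactants: 13 diol; 14 N,N-dimethylacetamide dimethyl acetal
Product: 15 (4E,8R,9S,11R)-8-hydroxy-N,N,4,8-tetramethyl-13-(2-methyl-1,3-dioxolan-2-yl)-11-(prop-1-en-2-yl)-9-(triethylsilyloxy)tridec-4-enamide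
Conditions: MeC(OMe)2NMe2 (5 equiv), xylenes, 140 °C
Reagents that add atoms: N,N-dimethylacetamide dimethyl acetal (14), CC(OC)(OC)N(C)C
Why: Eschenmoser–Claisen rearrangement via the ketene N,O-acetal and a chair transition state should give the E-C7=C8 alkene and the C9–C10 bond, and the dimethylamide so formed cannot lactonise onto the C8 hydroxyl made in the next step.

Step 9
Reactants: 15 E amide
Product: 16 (4R)-4-hydroxy-N,N-dimethyl-4-[(2R,5R)-5-methyl-5-[(1S,3R)-5-(2-methyl-1,3-dioxolan-2-yl)-3-(prop-1-en-2-yl)-1-(triethylsilyloxy)pentyl]oxolan-2-yl]pentanamide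
Conditions: Re2O7 (2 equiv), 2,6-lutidine, CH2Cl2, 0 °C to rt
Reagents that add atoms: dirhenium heptoxide, O=[Re](=O)(=O)O[Re](=O)(=O)=O
Why: Syn-oxidative cyclisation of a bishomoallylic tertiary alcohol by heptavalent rhenium (perrhenate ester, [3+2] addition of O–Re=O to the alkene, 5-exo): the ring oxygen and the new hydroxyl add to one face of the E-alkene, and the usual 2,5-trans preference with the bulky C3 chain pseudo-equatorial should give 7R and 8R from 4R.

Step 10
Reactants: 16 oxolane carbinol
Product: 17 (4R)-4-(tert-butyldimethylsilyloxy)-N,N-dimethyl-4-[(2R,5R)-5-methyl-5-[(1S,3R)-5-(2-methyl-1,3-dioxolan-2-yl)-3-(prop-1-en-2-yl)-1-(triethylsilyloxy)pentyl]oxolan-2-yl]pentanamide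
Conditions: t-BuMe2SiOTf, 2,6-lutidine, CH2Cl2, 0 °C
Reagents that add atoms: tert-butyldimethylsilyl triflate, CC(C)(C)[Si](C)(C)OS(=O)(=O)C(F)(F)F
Why: Silyl triflate silylation of the hindered tertiary alcohol; the ether keeps the C11 aldehyde made next from closing to a lactol and is the one group that outlasts step 12.

Step 11
Reactants: 17 bis-silylated amide
Product: 18 (4R)-4-(tert-butyldimethylsilyloxy)-4-[(2R,5R)-5-methyl-5-[(1S,3R)-5-(2-methyl-1,3-dioxolan-2-yl)-3-(prop-1-en-2-yl)-1-(triethylsilyloxy)pentyl]oxolan-2-yl]pentanal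
Conditions: LiAlH(OEt)3 (from LiAlH4 and EtOAc, Et2O, 0 °C), Et2O–THF, 0 °C; aqueous work-up
Reagents that add atoms: none
Why: Partial reduction of a tertiary amide with LiAlH(OEt)3 stops at the tetrahedral aluminate, which gives the aldehyde only on work-up; no stereocentre is touched.

Step 12
Reactants: 18 protected aldehyde
Product: 19 (4R)-4-(tert-butyldimethylsilyloxy)-4-[(2R,5R)-5-[(1S,3R)-1-hydroxy-6-oxo-3-(prop-1-en-2-yl)heptyl]-5-methyloxolan-2-yl]pentanal
Conditions: TsOH·H2O (10 mol%), acetone–H2O (10:1), rt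
Reagents that add atoms: water, O
Why: Acid-catalysed trans-ketalisation/hydrolysis frees the methyl ketone and cleaves the secondary triethylsilyl ether, while the tertiary tert-butyldimethylsilyl ether is far slower to hydrolyse and should stay.

Step 13
Reactants: 19 hydroxy keto aldehyde
Product: 20 (1S,3R)-1-[(2R,5R)-5-[(2R)-2-(tert-butyldimethylsilyloxy)-5-oxopentan-2-yl]-2-methyloxolan-2-yl]-6-oxo-3-(prop-1-en-2-yl)heptyl acetate
Conditions: Ac2O, pyridine, DMAP (cat.), CH2Cl2, 0 °C
Reagents that add atoms: acetic anhydride, CC(=O)OC(C)=O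
Why: Acylation of the only free hydroxyl (nucleophilic catalysis by DMAP) installs the C3 acetate of the target before the ring is closed.

Step 14
Reactants: 20 seco keto aldehyde
Product: 21 (1R,3S,4R,7R,8R,12R)-3-acetoxy-8-(tert-butyldimethylsilyloxy)-4,7-epoxy-12-hydroxycembr-15(17)-en-11-one
Conditions: aminoindanol-derived N-C6F5 triazolium tetrafluoroborate (20 mol%), i-Pr2NEt (20 mol%), toluene, 40 °C, 20 added by syringe pump to 1 mM
Reagents that add atoms: none
Why: Proposed new method: the triazolylidene adds to the C11 aldehyde of 20 and, after proton transfer, the resulting Breslow enaminol (an acyl-anion equivalent) attacks the C12 methyl ketone; proton transfer and loss of the carbene then release the tertiary α-ketol, so the carbocycle, the C11 ketone and the C12 carbinol arise in one redox-neutral event with no reagent atoms added. The closest known reaction type is the carbene-catalysed intramolecular crossed aldehyde–ketone benzoin reaction that gives five- and six-membered tertiary ketols (with its thiamine diphosphate enzyme counterpart); its use for a large ring is the untested part. The ring closes in a 14-exo-trig mode onto the ketone (13 atoms if counted through the ether oxygen), helped by the rigid 2,5-trans oxolane and the bulky C8 silyl ether that fold the chain. The C12 stereocentre is set by which ketone face the enaminol attacks, and the chiral aminoindanol backbone of the catalyst is the controlling element (both antipodes are to be tried on the enantiopure substrate so that catalyst and macrocycle bias are matched for 12R). The step needs cross-selectivity over aldehyde–aldehyde acyloin formation, aldol and Stetter pathways: there is one aldehyde per molecule at high dilution, aliphatic homo-acyloins form reversibly whereas the hindered tertiary ketol is not readily re-opened, the weak amine base does not enolise the carbonyls, the C8 oxygen is silylated so that the aldehyde is not locked as a lactol, and the isopropenyl group is still unoxidised so that no Michael acceptor is present. On bond-energy grounds the addition of an aldehyde acyl-anion equivalent to a dialkyl ketone is expected to be exergonic by a few kcal/mol, enough to carry an unstrained large ring.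

Step 15
Reactants: 21 macrocyclic ketol
Product: 22 (1R,3S,4R,7R,8R,12R)-3-acetoxy-8-(tert-butyldimethylsilyloxy)-4,7-epoxy-12,16-dihydroxycembr-15(17)-en-11-one
Conditions: SeO2 (0.5 equiv), t-BuOOH, CH2Cl2, rt
Reagents that add atoms: tert-butyl hydroperoxide (oxygen delivered through SeO2), CC(C)(C)OO
Why: SeO2-catalysed allylic oxidation (ene reaction then [2,3]-sigmatropic shift) should hydroxylate the methyl group of the isopropenyl unit, the only allylic CH3 in 21, in preference to the tertiary allylic C1–H.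

Step 16
Reactants: 22 allylic alcohol
Product: 24 (1R,3S,4R,7R,8R,12R)-3-acetoxy-8-(tert-butyldimethylsilyloxy)-4,7-epoxy-12-hydroxy-11-oxocembr-15(17)-en-16-oic acid, via enal 23 (not isolated)
Conditions: MnO2, CH2Cl2, rt; then NaClO2, NaH2PO4, 2-methyl-2-butene, t-BuOH–H2O, 0 °C
Reagents that add atoms: sodium chlorite, [Na+].[O-]Cl=O
Why: MnO2 oxidises only the allylic alcohol and the Pinnick oxidation then takes the enal to the acrylic acid without touching the ketone, the tertiary alcohols or the alkene.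

Step 17
Reactants: 24 hydroxy acid
Product: 26 (1R,3S,4R,7R,8R,12R)-3-acetoxy-8-(tert-butyldimethylsilyloxy)-4,7-epoxy-11-oxocembr-15(17)-en-16,12-olide, via mixed anhydride 25 (not isolated)
Conditions: 2,4,6-Cl3C6H2COCl, Et3N, THF, rt; then DMAP, toluene, 80 °C, 1 mM
Reagents that add atoms: none
Why: Yamaguchi lactonisation: the acyl-pyridinium formed from mixed anhydride 25 is attacked by the only free hydroxyl, the C12 ketol OH held 1,4 to C1 on the carbocycle, to close the seven-membered ring (7-exo-trig) with retention at C12, and the α-keto carbinol cannot ionise or eliminate.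

Step 18
Reactants: 26 silylated lactone
Product: 27 (1R,3S,4R,7R,8R,12R)-3-acetoxy-4,7-epoxy-8-hydroxy-11-oxocembr-15(17)-en-16,12-olide (target)
Conditions: HF·pyridine, THF, 0 °C to rt
Reagents that add atoms: none
Why: Fluoride-driven cleavage of the tertiary silyl ether under mildly acidic conditions leaves the acetate, the ketone and the α-methylene lactone untouched and gives the target.

**Compound list**

1 | (+)-limonene 1,2-oxide, (4R), cis/trans mixture at the epoxide | C=C(C)[C@@H]1CCC2(C)OC2C1 | starting material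
2 | (3R)-6-oxo-3-(prop-1-en-2-yl)heptanal | CC(=O)CC[C@H](CC=O)C(C)=C | intermediate
3 | 2-bromopropene | CC(Br)=C | starting material
4 | (5R,7RS)-7-hydroxy-8-methyl-5-(prop-1-en-2-yl)non-8-en-2-one | CC(=O)CC[C@H](CC(O)C(C)=C)C(C)=C | intermediate
5 | 2-methyl-2-[(3R,5RS)-5-hydroxy-6-methyl-3-(prop-1-en-2-yl)hept-6-en-1-yl]-1,3-dioxolane | CC1(OCCO1)CC[C@H](CC(O)C(C)=C)C(C)=C | intermediate
6 | triethyl orthoacetate | CC(OCC)(OCC)OCC | starting material
7 | ethyl (4E,7R)-4-methyl-9-(2-methyl-1,3-dioxolan-2-yl)-7-(prop-1-en-2-yl)non-4-enoate | CC1(OCCO1)CC[C@H](C/C=C(\C)CCC(=O)OCC)C(C)=C | intermediate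
8 | ethyl 3-[(2S,3S)-2-methyl-3-[(2R)-4-(2-methyl-1,3-dioxolan-2-yl)-2-(prop-1-en-2-yl)butyl]oxiran-2-yl]propanoate | CC1(OCCO1)CC[C@H](C[C@@H]2O[C@@]2(C)CCC(=O)OCC)C(C)=C | intermediate (not isolated)
9 | (5R)-5-[(1S,3R)-1-hydroxy-5-(2-methyl-1,3-dioxolan-2-yl)-3-(prop-1-en-2-yl)pentyl]-5-methyloxolan-2-one | CC1(OCCO1)CC[C@H](C[C@H](O)[C@@]2(C)CCC(=O)O2)C(C)=C | intermediate
10 | triethylsilyl ether of 9 | CC1(OCCO1)CC[C@H](C[C@H](O[Si](CC)(CC)CC)[C@@]2(C)CCC(=O)O2)C(C)=C | intermediate
11 | isopropenylmagnesium bromide | CC(=C)[Mg]Br | starting material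
12 | lactol from 10, (5R)-oxolan-2-ol, anomer mixture | CC1(OCCO1)CC[C@H](C[C@H](O[Si](CC)(CC)CC)[C@@]2(C)CCC(O)O2)C(C)=C | intermediate (not isolated)
13 | (3RS,6R,7S,9R)-2,6-dimethyl-11-(2-methyl-1,3-dioxolan-2-yl)-9-(prop-1-en-2-yl)-7-(triethylsilyloxy)undec-1-ene-3,6-diol | CC1(OCCO1)CC[C@H](C[C@H](O[Si](CC)(CC)CC)[C@](C)(O)CCC(O)C(C)=C)C(C)=C | intermediate
14 | N,N-dimethylacetamide dimethyl acetal | CC(OC)(OC)N(C)C | starting material
15 | (4E,8R,9S,11R)-8-hydroxy-N,N,4,8-tetramethyl-13-(2-methyl-1,3-dioxolan-2-yl)-11-(prop-1-en-2-yl)-9-(triethylsilyloxy)tridec-4-enamide | CC1(OCCO1)CC[C@H](C[C@H](O[Si](CC)(CC)CC)[C@](C)(O)CC/C=C(\C)CCC(=O)N(C)C)C(C)=C | intermediate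
16 | (4R)-4-hydroxy-N,N-dimethyl-4-[(2R,5R)-5-methyl-5-[(1S,3R)-5-(2-methyl-1,3-dioxolan-2-yl)-3-(prop-1-en-2-yl)-1-(triethylsilyloxy)pentyl]oxolan-2-yl]pentanamide | CC1(OCCO1)CC[C@H](C[C@H](O[Si](CC)(CC)CC)[C@@]2(C)CC[C@@H](O2)[C@](C)(O)CCC(=O)N(C)C)C(C)=C | intermediate
17 | tert-butyldimethylsilyl ether of 16 at the tertiary hydroxyl | CC1(OCCO1)CC[C@H](C[C@H](O[Si](CC)(CC)CC)[C@@]2(C)CC[C@@H](O2)[C@](C)(O[Si](C)(C)C(C)(C)C)CCC(=O)N(C)C)C(C)=C | intermediate
18 | (4R)-4-(tert-butyldimethylsilyloxy)-4-[(2R,5R)-5-methyl-5-[(1S,3R)-5-(2-methyl-1,3-dioxolan-2-yl)-3-(prop-1-en-2-yl)-1-(triethylsilyloxy)pentyl]oxolan-2-yl]pentanal | CC1(OCCO1)CC[C@H](C[C@H](O[Si](CC)(CC)CC)[C@@]2(C)CC[C@@H](O2)[C@](C)(O[Si](C)(C)C(C)(C)C)CCC=O)C(C)=C | intermediate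
19 | (4R)-4-(tert-butyldimethylsilyloxy)-4-[(2R,5R)-5-[(1S,3R)-1-hydroxy-6-oxo-3-(prop-1-en-2-yl)heptyl]-5-methyloxolan-2-yl]pentanal | CC(=O)CC[C@H](C[C@H](O)[C@@]1(C)CC[C@@H](O1)[C@](C)(O[Si](C)(C)C(C)(C)C)CCC=O)C(C)=C | intermediate
20 | (1S,3R)-1-[(2R,5R)-5-[(2R)-2-(tert-butyldimethylsilyloxy)-5-oxopentan-2-yl]-2-methyloxolan-2-yl]-6-oxo-3-(prop-1-en-2-yl)heptyl acetate | CC(=O)CC[C@H](C[C@H](OC(C)=O)[C@@]1(C)CC[C@@H](O1)[C@](C)(O[Si](C)(C)C(C)(C)C)CCC=O)C(C)=C | intermediate
21 | (1R,3S,4R,7R,8R,12R)-3-acetoxy-8-(tert-butyldimethylsilyloxy)-4,7-epoxy-12-hydroxycembr-15(17)-en-11-one (14-membered carbocycle) | C=C(C)[C@@H]1CC[C@@](C)(O)C(=O)CC[C@@](C)(O[Si](C)(C)C(C)(C)C)[C@H]2CC[C@@](C)(O2)[C@@H](OC(C)=O)C1 | intermediate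
22 | 16-hydroxy derivative of 21 (allylic alcohol) | C=C(CO)[C@@H]1CC[C@@](C)(O)C(=O)CC[C@@](C)(O[Si](C)(C)C(C)(C)C)[C@H]2CC[C@@](C)(O2)[C@@H](OC(C)=O)C1 | intermediate
23 | 16-al of 21 (α-substituted acrolein) | C=C(C=O)[C@@H]1CC[C@@](C)(O)C(=O)CC[C@@](C)(O[Si](C)(C)C(C)(C)C)[C@H]2CC[C@@](C)(O2)[C@@H](OC(C)=O)C1 | intermediate (not isolated)
24 | 16-oic acid of 21 (α-substituted acrylic acid) | C=C(C(=O)O)[C@@H]1CC[C@@](C)(O)C(=O)CC[C@@](C)(O[Si](C)(C)C(C)(C)C)[C@H]2CC[C@@](C)(O2)[C@@H](OC(C)=O)C1 | intermediate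
25 | mixed anhydride of 24 with 2,4,6-trichlorobenzoic acid | C=C(C(=O)OC(=O)c3c(Cl)cc(Cl)cc3Cl)[C@@H]1CC[C@@](C)(O)C(=O)CC[C@@](C)(O[Si](C)(C)C(C)(C)C)[C@H]2CC[C@@](C)(O2)[C@@H](OC(C)=O)C1 | intermediate (not isolated)
26 | (1R,3S,4R,7R,8R,12R)-3-acetoxy-8-(tert-butyldimethylsilyloxy)-4,7-epoxy-11-oxocembr-15(17)-en-16,12-olide | C=C1C(=O)O[C@]2(C)CC[C@@H]1C[C@H](OC(C)=O)[C@@]1(C)CC[C@@H](O1)[C@](C)(O[Si](C)(C)C(C)(C)C)CCC2=O | intermediate
27 | (1R,3S,4R,7R,8R,12R)-3-acetoxy-4,7-epoxy-8-hydroxy-11-oxocembr-15(17)-en-16,12-olide | C=C1C(=O)O[C@]2(C)CC[C@@H]1C[C@H](OC(C)=O)[C@@]1(C)CC[C@@H](O1)[C@](C)(O)CCC2=O | target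

**Totals and risks**

Total step count: 18. Longest linear sequence: 18 steps (1 to 27).

Step 14 (most likely to fail). The acyl-anion equivalent may add to the aldehyde of a second molecule faster than to the ketone, giving oligomeric acyloins. The closure may also stall at an unfavourable equilibrium, or the two ketone faces may be poorly distinguished. The fallback sets out from 20 and replaces the carbene catalysis by an irreversible reductive closure: a McMurry-type pinacol coupling with low-valent titanium (TiCl3(DME)1.5, Zn–Cu couple, DME, rt, slow addition), a known way to close 14-membered rings from keto aldehydes, should give the macrocyclic 11,12-diol F1. After separation of the 12R isomers, the secondary C11 hydroxyl is oxidised with Dess–Martin periodinane, which brings the route back at 21.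

Step 17. Acylation of the hindered, hydrogen-bonded tertiary ketol hydroxyl may be too slow, so that the activated acid oligomerises or the ketol undergoes a base-induced α-ketol shift on heating. The fallback sets out from 22 and closes the ring at the aldehyde oxidation level: MnO2 gives enal 23, which is now isolated; with catalytic CSA the C12 hydroxyl adds reversibly to the aldehyde to give the seven-membered lactol F2, and Fétizon oxidation (Ag2CO3 on Celite, benzene, reflux) drains this equilibrium to the lactone, returning at 26.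

Step 9. The cyclisation may show poor facial selectivity (2,5-cis ring, or the wrong C7/C8 pair), and the perrhenic acid formed may strip the silyl ether or the dioxolane. The fallback sets out from 10 and replaces the syn-oxidative cyclisation by epoxide opening on a Z-alkene under reagent control.
- Lactone 10 is reduced with i-Bu2AlH and lactol 12 is isolated.
- Still–Gennari olefination (methyl 2-[bis(2,2,2-trifluoroethoxy)phosphoryl]propanoate, KN(SiMe3)2, 18-crown-6, THF, −78 °C) gives the Z-enoate F3, and i-Bu2AlH reduces it to the Z-allylic alcohol F4.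
- Sharpless asymmetric epoxidation (Ti(OiPr)4, D-(−)-diethyl tartrate, t-BuOOH) gives the (7S,8R)-epoxy alcohol F5. With CSA the C4 hydroxyl opens it 5-exo at C7 with inversion to the oxolane diol F6, which has the 7R,8R configuration.
- Selective tosylation of the primary hydroxyl gives the tosylate F7, and K2CO3 in MeOH closes the terminal epoxide F8.
- Opening of F8 at its CH2 terminus with LiCH2C(O)NMe2 (from N,N-dimethylacetamide and LiN(i-Pr)2) returns the route at 16.

**Further compounds**

F1 | step 14 | macrocyclic 11,12-diol (C11 carbinol as a mixture, 12R shown) | C=C(C)[C@@H]1CC[C@@](C)(O)C(O)CC[C@@](C)(O[Si](C)(C)C(C)(C)C)[C@H]2CC[C@@](C)(O2)[C@@H](OC(C)=O)C1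
F2 | step 17 | seven-membered lactol (16-hydroxy-16,12-epoxy compound, C16 as a mixture) | C=C1C(O)O[C@]2(C)CC[C@@H]1C[C@H](OC(C)=O)[C@@]1(C)CC[C@@H](O1)[C@](C)(O[Si](C)(C)C(C)(C)C)CCC2=O
F3 | step 9 | Z-enoate, methyl (2Z,6R,7S,9R)-6-hydroxy-2,6-dimethyl-11-(2-methyl-1,3-dioxolan-2-yl)-9-(prop-1-en-2-yl)-7-(triethylsilyloxy)undec-2-enoate | CC1(OCCO1)CC[C@H](C[C@H](O[Si](CC)(CC)CC)[C@](C)(O)CC/C=C(/C)C(=O)OC)C(C)=C
F4 | step 9 | Z-allylic alcohol from F3 | CC1(OCCO1)CC[C@H](C[C@H](O[Si](CC)(CC)CC)[C@](C)(O)CC/C=C(/C)CO)C(C)=C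
F5 | step 9 | (7S,8R)-epoxy alcohol (cis-epoxide) | CC1(OCCO1)CC[C@H](C[C@H](O[Si](CC)(CC)CC)[C@](C)(O)CC[C@@H]2O[C@]2(C)CO)C(C)=C
F6 | step 9 | oxolane 1,2-diol (7R,8R) | CC1(OCCO1)CC[C@H](C[C@H](O[Si](CC)(CC)CC)[C@@]2(C)CC[C@@H](O2)[C@](C)(O)CO)C(C)=C
F7 | step 9 | primary tosylate of F6 | CC1(OCCO1)CC[C@H](C[C@H](O[Si](CC)(CC)CC)[C@@]2(C)CC[C@@H](O2)[C@](C)(O)COS(=O)(=O)c3ccc(C)cc3)C(C)=C
F8 | step 9 | terminal 2,2-disubstituted epoxide at C8 | CC1(OCCO1)CC[C@H](C[C@H](O[Si](CC)(CC)CC)[C@@]2(C)CC[C@@H](O2)[C@@]3(C)CO3)C(C)=C
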